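**Plan**

1. Numbering (germacrane): lactone C12(=O)–C11(=C13H2), O–C6, ring-fusion C7, acyloxy C8, C9H2, epoxide C10(Me)–C1, C2=C3, C4(C15H2OH)=C5. Retrosynthetic cuts, in order: O–Si at C15; C2=C3 (ring-closing metathesis, opens the ten-membered ring); the 1,10-oxirane (back to the E-alkene of a terminal diene); the C8 ester; then C7–C11, which opens the lactone ring.
2. Feature that allows the lactone closure: in the γ-lactone ring (O–C6–C7–C11–C12) the α-carbon C11 is linked through C12–O–C6 to C7, and C7 carries its C–C bond anti to the C8 oxygen. C7–C11 and C8–O are therefore the two ends of an opened trans-7,8-oxirane, so an O6-acrylate of a 6-hydroxy-7,8-epoxide can close the ring 5-exo through its phosphine-generated α-carbanion, giving the methylene lactone, C7 and the free C8–OH in one event.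
3. Further cuts of the acyclic epoxy alcohol: the two terminal vinyl groups (C1–C2 and C3–C4, twofold Stille), C6–C7 (alkenylzinc + ynal) and C8–C9 (allyl–alkynyl coupling), leading to prop-2-yn-1-ol and a silyl propargyl ether.
4. Forward order: open chain first (C8–C9, C6–C7, vinyl groups), then the lactone ring, acylation at O8, epoxidation, and the ten-membered carbocycle last.
5. Stereochemistry: C6 and the 7,8-oxirane from one Sharpless kinetic resolution (C7 then by inversion, C8 by retention); C1/C10 from reagent-controlled Shi epoxidation of an E-alkene made by syn-carboalumination; ring-cis C4=C5 from trans-hydroalumination/iodination; side-chain Z from a butenolide; 2Z from ring size in the metathesis.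

Key step: step 10

Remark: TBS = tert-butyldimethylsilyl; compounds 11, 13 and 14 are racemic at C6 until the resolution in step 8.

**Route**

Step 1
Reactants: 1 prop-2-yn-1-ol
Product: 3 (E)-3-iodo-2-methylprop-2-en-1-ol, via alkenylalane 2 (not isolated)
Conditions: AlMe3 (3 equiv), Cp2ZrCl2 (0.25 equiv), CH2Cl2, 0 °C to rt; then I2, THF, −30 to 0 °C
Reagents that add atoms: trimethylaluminum C[Al](C)C; iodine II
Why: Zirconocene-catalysed Negishi carboalumination adds Me–Al syn across the alkyne with aluminium at the terminus, and iodinolysis with retention should give the E-iodide whose geometry later becomes that of the trans 1,10-oxirane.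

Step 2
Reactants: 3 (E)-3-iodo-2-methylprop-2-en-1-ol
Product: 4 (E)-3-bromo-1-iodo-2-methylprop-1-ene
Conditions: CBr4, PPh3, CH2Cl2, 0 °C
Reagents that add atoms: carbon tetrabromide BrC(Br)(Br)Br
Why: Appel bromination of a primary allylic alcohol proceeds under neutral conditions without allylic transposition or loss of alkene geometry.

Step 3
Reactants: 4 (E)-3-bromo-1-iodo-2-methylprop-1-ene
Product: 5 (E)-1-iodo-2-methylpent-1-en-4-yne
Conditions: ethynylmagnesium bromide (THF), CuBr·SMe2 (10 mol %), THF, 0 °C to rt
Reagents that add atoms: ethynylmagnesium bromide C#C[Mg]Br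
Why: Copper-catalysed coupling of an alkynyl Grignard reagent with a primary allylic bromide should give the skipped enyne (C8–C9 bond) by direct substitution, the alkenyl iodide being inert to the organocopper at this temperature.

Step 4
Reactants: 6 tert-butyldimethyl(prop-2-yn-1-yloxy)silane
Product: 8 4-[(tert-butyldimethylsilyl)oxy]but-2-ynal, via lithium acetylide 7 (not isolated)
Conditions: n-BuLi, THF, −78 °C; DMF, −78 to 0 °C; inverse quench into aq. KH2PO4
Reagents that add atoms: N,N-dimethylformamide CN(C)C=O
Why: Formylation of a lithium acetylide with DMF followed by a buffered inverse quench is the standard route to ynals and avoids amine addition to the product.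

Step 5
Reactants: 5 (E)-1-iodo-2-methylpent-1-en-4-yne, 8 4-[(tert-butyldimethylsilyl)oxy]but-2-ynal
Product: 11 rac-(5E,8E)-1-[(tert-butyldimethylsilyl)oxy]-9-iodo-8-methylnona-5,8-dien-2-yn-4-ol, via alkenylzirconocene chloride 9 (not isolated), via alkenyl(methyl)zinc 10 (not isolated)
Conditions: 5, Cp2Zr(H)Cl, CH2Cl2, rt; ZnMe2, −65 °C; then 8, 0 °C; aq. NH4Cl
Reagents that add atoms: none
Why: Hydrozirconation of the terminal alkyne (syn, metal at the terminus) and zirconium-to-zinc transmetalation give an E-alkenylzinc that should add 1,2 to the ynal and form the C6–C7 bond with the E C7=C8 alkene in place, the carbinol being racemic at this stage.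

Step 6
Reactants: 11 rac-(5E,8E)-1-[(tert-butyldimethylsilyl)oxy]-9-iodo-8-methylnona-5,8-dien-2-yn-4-ol
Product: 13 rac-(2Z,5E,8E)-1-[(tert-butyldimethylsilyl)oxy]-2,9-diiodo-8-methylnona-2,5,8-trien-4-ol, via cyclic alkenylalanate 12 (not isolated)
Conditions: NaAlH2(OCH2CH2OMe)2, THF, 0 °C; then I2, THF, −78 to 0 °C
Reagents that add atoms: iodine II
Why: Hydroxyl-directed trans-hydroalumination of the propargylic alcohol places aluminium on the distal alkyne carbon (C4) cis to the carbinol carbon, and iodination with retention should give the Z-iodide that fixes the ring-cis geometry of C4=C5.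

Step 7
Reactants: 13 rac-(2Z,5E,8E)-1-[(tert-butyldimethylsilyl)oxy]-2,9-diiodo-8-methylnona-2,5,8-trien-4-ol
Product: 14 rac-(3E,6E,9E)-3-{[(tert-butyldimethylsilyl)oxy]methyl}-9-methyldodeca-1,3,6,9,11-pentaen-5-ol
Conditions: tributyl(vinyl)stannane (2.5 equiv), PdCl2(MeCN)2 (5 mol %), DMF, rt
Reagents that add atoms: tributyl(vinyl)stannane C=C[Sn](CCCC)(CCCC)CCCC
Why: A twofold Stille coupling with retention at both alkenyl iodides should install the two terminal vinyl groups (future C2 and C3) in one operation.

Step 8
Reactants: 14 rac-(3E,6E,9E)-3-{[(tert-butyldimethylsilyl)oxy]methyl}-9-methyldodeca-1,3,6,9,11-pentaen-5-ol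
Product: 15 (1R,2E)-3-{[(tert-butyldimethylsilyl)oxy]methyl}-1-{(2R,3R)-3-[(2E)-2-methylpenta-2,4-dien-1-yl]oxiran-2-yl}penta-2,4-dien-1-ol
Conditions: Ti(OiPr)4 (20 mol %), D-(−)-diisopropyl tartrate (24 mol %), t-BuOOH (0.55 equiv), 4 Å MS, CH2Cl2, −20 °C
Reagents that add atoms: tert-butyl hydroperoxide CC(C)(C)OO
Why: In this Sharpless kinetic resolution the S-enantiomer of 14 should react fast with the D-(−)-tartrate catalyst at the E-disubstituted C7=C8 alkene to give the erythro epoxy alcohol (setting C6 and both oxirane carbons), while the R-enantiomer stays behind and the cis-substituted dienyl alkene is a poor substrate.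

Step 9
Reactants: 15 (1R,2E)-3-{[(tert-butyldimethylsilyl)oxy]methyl}-1-{(2R,3R)-3-[(2E)-2-methylpenta-2,4-dien-1-yl]oxiran-2-yl}penta-2,4-dien-1-ol
Product: 16 acrylate (prop-2-enoate) ester of 15 at the C6 hydroxyl
Conditions: acryloyl chloride, Et3N, CH2Cl2, −78 to 0 °C
Reagents that add atoms: acryloyl chloride C=CC(=O)Cl
Why: Acylation of the secondary alcohol with an acid chloride and an amine base leaves the epoxide and the stereocentres untouched.

Step 10
Reactants: 16 acrylate ester of 15
Product: 19 (4R,5R)-5-[(1E)-2-{[(tert-butyldimethylsilyl)oxy]methyl}buta-1,3-dien-1-yl]-4-[(1R,3E)-1-hydroxy-3-methylhexa-3,5-dien-1-yl]-3-methylideneoxolan-2-one, via phosphonium enolate 17 (not isolated), via phosphonium alkoxide 18 (not isolated)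
Conditions: PMe3 (30 mol %), t-BuOH (0.02 M), sealed tube, 40 °C
Reagents that add atoms: none
Why: Proposed new method: PMe3 adds reversibly to the acrylate β-carbon (C13) to give ester enolate 17, whose α-carbon (C11) attacks the neighbouring oxirane carbon C7 anti to its C–O bond, and the C8 alkoxide of 18 (relayed by t-BuOH) then removes the C11 proton and expels PMe3 to unveil the exocyclic methylene. The closest known reaction types are the phosphine-catalysed intramolecular Morita–Baylis–Hillman alkylation of enones with tethered epoxides and the C-2-selective cyclisation of 2,3-epoxy alcohol carbamates; the untested element is an acrylate whose ester oxygen lies inside the forming ring, which is argued to be feasible because the enolate C–O bond rotates freely. The γ-lactone closes in the 5-exo-tet mode, the 6-endo attack at C8 being stereoelectronically disfavoured as in the carbamate case. C7 is the only new stereocentre and is fixed by inversion at the oxirane carbon, so the erythro epoxy alcohol from step 8 translates into the trans H6/H7 lactone with the 8R carbinol retained. The step needs the intramolecular alkylation to outrun acrylate dimerisation (Rauhut–Currier) and direct phosphine attack on the epoxide; dilution, the protic medium and the short O6–C12 tether should secure this, and the dienes and silyl ether are inert to PMe3.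

Step 11
Reactants: 20 3-methylfuran-2(5H)-one
Product: 22 (Z)-4-acetoxy-2-methylbut-2-enoic acid, via sodium hydroxy carboxylate 21 (not isolated)
Conditions: NaOH (1.0 equiv), H2O–MeOH, rt; evaporate; Ac2O, pyridine, DMAP (cat.), 0 °C to rt; cold aq. HCl to pH 3
Reagents that add atoms: sodium hydroxide [Na+].[OH-]; acetic anhydride CC(=O)OC(C)=O
Why: Saponification opens the butenolide with the Z geometry fixed by the ring, and acetylation of the carboxylate salt before acidification should prevent relactonisation.

Step 12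
Reactants: 19 hydroxy methylene lactone, 22 (Z)-4-acetoxy-2-methylbut-2-enoic acid
Product: 24 (2Z)-4-acetoxy-2-methylbut-2-enoate ester of 19 at the C8 hydroxyl, via mixed anhydride 23 (not isolated)
Conditions: 22, 2,4,6-trichlorobenzoyl chloride, Et3N, toluene, rt; then 19, DMAP, rt
Reagents that add atoms: none
Why: Yamaguchi esterification through the mixed anhydride should acylate the hindered secondary C8 alcohol without Z-to-E isomerisation of the angelate-type acid.

Step 13
Reactants: 24 C8 ester of 19
Product: 25 (1R,10R)-1,10-epoxide of 24 (side chain terminus now a (2R,3R)-3-ethenyl-2-methyloxiran-2-yl group)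
Conditions: D-fructose-derived Shi ketone (30 mol %), KHSO5 (Oxone), K2CO3, Bu4NHSO4, MeCN–CH2(OMe)2–aq. Na2B4O7 buffer (pH 10.5), 0 °C
Reagents that add atoms: potassium peroxymonosulfate [K+].[O-]S(=O)(=O)OO
Why: In this Shi epoxidation the chiral dioxirane should attack the most electron-rich, trisubstituted alkene of the isoprenoid diene (the other diene is deactivated by two allylic oxygens and the enoates are inert) through the spiro transition state that gives the (1R,10R) trans-epoxide under reagent control.

Step 14
Reactants: 25 vinyl epoxide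
Product: 26 15-O-TBS ether of the target
Conditions: second-generation Grubbs catalyst RuCl2(=CHPh)(H2IMes)(PCy3) (10 mol %), CH2Cl2 (1 mM), 40 °C
Reagents that add atoms: none
Why: Ring-closing metathesis between the vinyl epoxide and the terminal alkene of the diene releases ethene and should close the ten-membered ring with the Z C2=C3 bond that the ring size demands, the alternative seven-membered closure onto the lactone methylene being blocked because it would need a trans-fused oxirane.

Step 15
Reactants: 26 15-O-TBS ether of the target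
Product: 27 target, (1R,2Z,4E,6R,7R,8R,10R)-8-{[(2Z)-4-acetoxy-2-methylbut-2-enoyl]oxy}-1,10-epoxy-15-hydroxygermacra-2,4,11(13)-trien-12,6-olide
Conditions: Bu4NF, AcOH (1:1), THF, 0 °C to rt
Reagents that add atoms: none
Why: Acetic acid-buffered fluoride should cleave the primary allylic silyl ether without opening the vinyl epoxide, cleaving the acetate or adding to the methylene lactone.

**Compound list**

1 | prop-2-yn-1-ol | C#CCO | starting material
2 | dimethylaluminium (2E)-3-(dimethylalumanyl)-2-methylprop-2-en-1-olate (alkenylalane, not isolated) | C[Al](C)OC/C(C)=C/[Al](C)C | intermediate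
3 | (E)-3-iodo-2-methylprop-2-en-1-ol | OC/C(C)=C/I | intermediate
4 | (E)-3-bromo-1-iodo-2-methylprop-1-ene | BrC/C(C)=C/I | intermediate
5 | (E)-1-iodo-2-methylpent-1-en-4-yne | C#CC/C(C)=C/I | intermediate
6 | tert-butyldimethyl(prop-2-yn-1-yloxy)silane | C#CCO[Si](C)(C)C(C)(C)C | starting material
7 | lithium acetylide of 6 (not isolated) | [Li]C#CCO[Si](C)(C)C(C)(C)C | intermediate
8 | 4-[(tert-butyldimethylsilyl)oxy]but-2-ynal | O=CC#CCO[Si](C)(C)C(C)(C)C | intermediate
9 | chloro[(1E,4E)-5-iodo-4-methylpenta-1,4-dien-1-yl]zirconocene (not isolated) | Cl[Zr](/C=C/C/C(C)=C/I)(C1C=CC=C1)C1C=CC=C1 | intermediate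
10 | [(1E,4E)-5-iodo-4-methylpenta-1,4-dien-1-yl](methyl)zinc (not isolated) | C[Zn]/C=C/C/C(C)=C/I | intermediate
11 | rac-(5E,8E)-1-[(tert-butyldimethylsilyl)oxy]-9-iodo-8-methylnona-5,8-dien-2-yn-4-ol | CC(C)(C)[Si](C)(C)OCC#CC(O)/C=C/C/C(C)=C/I | intermediate
12 | sodium cyclic alkenylalanate (2,5-dihydro-1,2-oxaluminol-2-uide with two 2-methoxyethoxy groups on Al; not isolated) | [Na+].COCCO[Al-]1(OCCOC)OC(/C=C/C/C(C)=C/I)C=C1CO[Si](C)(C)C(C)(C)C | intermediate
13 | rac-(2Z,5E,8E)-1-[(tert-butyldimethylsilyl)oxy]-2,9-diiodo-8-methylnona-2,5,8-trien-4-ol | CC(C)(C)[Si](C)(C)OC/C(I)=C/C(O)/C=C/C/C(C)=C/I | intermediate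
14 | rac-(3E,6E,9E)-3-{[(tert-butyldimethylsilyl)oxy]methyl}-9-methyldodeca-1,3,6,9,11-pentaen-5-ol | CC(C)(C)[Si](C)(C)OC/C(C=C)=C/C(O)/C=C/C/C(C)=C/C=C | intermediate
15 | (1R,2E)-3-{[(tert-butyldimethylsilyl)oxy]methyl}-1-{(2R,3R)-3-[(2E)-2-methylpenta-2,4-dien-1-yl]oxiran-2-yl}penta-2,4-dien-1-ol | CC(C)(C)[Si](C)(C)OC/C(C=C)=C/[C@@H](O)[C@H]1O[C@@H]1C/C(C)=C/C=C | intermediate
16 | acrylate ester of 15 | CC(C)(C)[Si](C)(C)OC/C(C=C)=C/[C@@H](OC(=O)C=C)[C@H]1O[C@@H]1C/C(C)=C/C=C | intermediate
17 | β-trimethylphosphonio ester enolate zwitterion from 16 (not isolated) | C[P+](C)(C)CC=C([O-])O[C@H](/C=C(CO[Si](C)(C)C(C)(C)C)\C=C)[C@H]1O[C@@H]1C/C(C)=C/C=C | intermediate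
18 | cyclised α-(trimethylphosphoniomethyl) lactone C8-alkoxide zwitterion (not isolated) | C[P+](C)(C)CC1C(=O)O[C@H](/C=C(CO[Si](C)(C)C(C)(C)C)\C=C)[C@H]1[C@H]([O-])C/C(C)=C/C=C | intermediate
19 | (4R,5R)-5-[(1E)-2-{[(tert-butyldimethylsilyl)oxy]methyl}buta-1,3-dien-1-yl]-4-[(1R,3E)-1-hydroxy-3-methylhexa-3,5-dien-1-yl]-3-methylideneoxolan-2-one | C=C1C(=O)O[C@H](/C=C(CO[Si](C)(C)C(C)(C)C)\C=C)[C@H]1[C@H](O)C/C(C)=C/C=C | intermediate
20 | 3-methylfuran-2(5H)-one | CC1=CCOC1=O | starting material
21 | sodium (Z)-4-hydroxy-2-methylbut-2-enoate (not isolated) | C/C(=C/CO)C(=O)[O-].[Na+] | intermediate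
22 | (Z)-4-acetoxy-2-methylbut-2-enoic acid | CC(=O)OC/C=C(/C)C(=O)O | intermediate
23 | mixed anhydride of 22 and 2,4,6-trichlorobenzoic acid (not isolated) | CC(=O)OC/C=C(/C)C(=O)OC(=O)c1c(Cl)cc(Cl)cc1Cl | intermediate
24 | (1R,3E)-1-{(2R,3R)-2-[(1E)-2-{[(tert-butyldimethylsilyl)oxy]methyl}buta-1,3-dien-1-yl]-4-methylidene-5-oxooxolan-3-yl}-3-methylhexa-3,5-dien-1-yl (2Z)-4-acetoxy-2-methylbut-2-enoate | C=C1C(=O)O[C@H](/C=C(CO[Si](C)(C)C(C)(C)C)\C=C)[C@H]1[C@H](OC(=O)/C(C)=C\COC(C)=O)C/C(C)=C/C=C | intermediate
25 | (1R)-1-{(2R,3R)-2-[(1E)-2-{[(tert-butyldimethylsilyl)oxy]methyl}buta-1,3-dien-1-yl]-4-methylidene-5-oxooxolan-3-yl}-2-[(2R,3R)-3-ethenyl-2-methyloxiran-2-yl]ethyl (2Z)-4-acetoxy-2-methylbut-2-enoate | C=C1C(=O)O[C@H](/C=C(CO[Si](C)(C)C(C)(C)C)\C=C)[C@H]1[C@H](OC(=O)/C(C)=C\COC(C)=O)C[C@@]2(C)O[C@@H]2C=C | intermediate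
26 | 15-O-tert-butyldimethylsilyl ether of the target | C=C1C(=O)O[C@@H]2/C=C(CO[Si](C)(C)C(C)(C)C)\C=C/[C@H]3O[C@]3(C)C[C@@H](OC(=O)/C(C)=C\COC(C)=O)[C@@H]12 | intermediate
27 | (1R,2Z,4E,6R,7R,8R,10R)-8-{[(2Z)-4-acetoxy-2-methylbut-2-enoyl]oxy}-1,10-epoxy-15-hydroxygermacra-2,4,11(13)-trien-12,6-olide (CNP0103272.1) | C=C1C(=O)O[C@@H]2/C=C(CO)\C=C/[C@H]3O[C@]3(C)C[C@@H](OC(=O)/C(C)=C\COC(C)=O)[C@@H]12 | target

**Step count and risks**

Total steps: 15. Longest linear sequence: 13 steps (1, 2, 3, 5–10, 12–15) from prop-2-yn-1-ol.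

Steps most likely to fail:

1. Step 10 (Proposed new method). The catalytic cycle may stall or divert: acrylate oligomerisation, 6-endo opening at C8, or oxa-Michael addition of the liberated C8 alkoxide to the new methylene lactone could outcompete the 5-exo alkylation. The fallback uses known chemistry, a stoichiometric stabilised carbanion followed by olefination. It sets out from 15: esterification with (diethoxyphosphoryl)acetic acid (DCC, DMAP, CH2Cl2) should give the diethylphosphonoacetate ester F1. KOtBu in THF at −40 to 0 °C generates the phosphonoacetate carbanion, which opens the oxirane at C7 with inversion (the first stage of a Wadsworth–Emmons cyclopropanation, held at low temperature so that phosphoryl transfer to the C8 alkoxide stays slow) to give the α-(diethoxyphosphoryl) hydroxy lactone F2. Paraformaldehyde added to the same flask completes a Horner–Wadsworth–Emmons methylenation and comes back to the route at 19.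

2. Step 14. Closure of the ten-membered ring is slow, so intermolecular metathesis (oligomers) or catalyst decomposition at the vinyl epoxide may dominate, and E/Z control rests on ring strain alone. The fallback replaces metathesis by a twofold Stille coupling that brings in C2=C3 with its Z geometry preformed. It sets out from 13, leaving out the vinylation: kinetic resolution under the conditions of step 8 should give the diiodo epoxy alcohol F3, acrylation the diiodo acrylate F4, and the cyclisation of step 10 the diiodo hydroxy lactone F5. F5 and (Z)-1,2-bis(tributylstannyl)ethene with PdCl2(MeCN)2 in DMF at high dilution should couple first at the less hindered C1 iodide and then intramolecularly at C4, giving the macrocyclic (1(10)E,2Z,4-cis) triene alcohol F6. Yamaguchi acylation with 22 gives the triene ester F7, and Shi epoxidation of its trisubstituted 1(10) alkene comes back to the route at 26.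

3. Step 13. Site selectivity between the two dienes may be incomplete, facial control may erode, and the methylene lactone may suffer at pH 10.5. The fallback moves the epoxidation before the acylation and uses hydroxyl direction instead of a dioxirane. It sets out from 19: VO(OiPr)3 with a chiral bishydroxamic acid ligand and cumene hydroperoxide in toluene epoxidises only the alkene homoallylic to the free C8 hydroxyl, under neutral conditions, to give the epoxy hydroxy lactone F8. Yamaguchi acylation of F8 with 22 as in step 12 comes back to the route at 25.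

**Further compounds**

F1 | step 10 | diethylphosphonoacetate ester of 15 | CC(C)(C)[Si](C)(C)OC/C(C=C)=C/[C@@H](OC(=O)CP(=O)(OCC)OCC)[C@H]1O[C@@H]1C/C(C)=C/C=C
F2 | step 10 | α-(diethoxyphosphoryl) hydroxy lactone (3-phosphono analogue of 19, C11 configuration undefined) | CCOP(=O)(OCC)C1C(=O)O[C@H](/C=C(CO[Si](C)(C)C(C)(C)C)\C=C)[C@H]1[C@H](O)C/C(C)=C/C=C
F3 | step 14 | diiodo epoxy alcohol (analogue of 15 with iodine in place of both vinyl groups) | CC(C)(C)[Si](C)(C)OC/C(I)=C/[C@@H](O)[C@H]1O[C@@H]1C/C(C)=C/I
F4 | step 14 | diiodo acrylate (acrylate ester of F3) | CC(C)(C)[Si](C)(C)OC/C(I)=C/[C@@H](OC(=O)C=C)[C@H]1O[C@@H]1C/C(C)=C/I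
F5 | step 14 | diiodo hydroxy lactone (analogue of 19 with iodine in place of both vinyl groups) | C=C1C(=O)O[C@H](/C=C(\I)CO[Si](C)(C)C(C)(C)C)[C@H]1[C@H](O)C/C(C)=C/I
F6 | step 14 | macrocyclic triene alcohol (15-O-TBS-8-hydroxygermacra-1(10)E,2Z,4,11(13)-tetraen-12,6-olide) | C=C1C(=O)O[C@@H]2/C=C(CO[Si](C)(C)C(C)(C)C)\C=C/C=C(C)/C[C@@H](O)[C@@H]12
F7 | step 14 | macrocyclic triene ester ((2Z)-4-acetoxy-2-methylbut-2-enoate of F6) | C=C1C(=O)O[C@@H]2/C=C(CO[Si](C)(C)C(C)(C)C)\C=C/C=C(C)/C[C@@H](OC(=O)/C(C)=C\COC(C)=O)[C@@H]12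
F8 | step 13 | epoxy hydroxy lactone ((1R,10R)-epoxide of 19) | C=C1C(=O)O[C@H](/C=C(CO[Si](C)(C)C(C)(C)C)\C=C)[C@H]1[C@H](O)C[C@@]2(C)O[C@@H]2C=C
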